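## Analysis of the target

Sodwanone B (22, C30H44O5) consists of two bicyclic halves joined by the C12–C12' ethylene bridge; atoms are numbered along the squalene-type chain, C1 to C12 in the western half and C1' to C12' in the eastern half, and a methyl group is named after the carbon that bears it. In the western half, ring A is an oxepan-3-one (ring O, C2 with two methyl groups, C3=O, C4, C5, C6, C7) trans-fused along C6–C7 to cyclohexane ring B (C6 to C11). Ring B carries four stereocentres, quaternary C6 (S), oxygen-bearing C7 (S), C10 (R) and C11 (R): in the chair the C6 methyl is axial, C6–C5, C7–O and C11–C12 are equatorial, and the C10 methyl is axial, cis to the C11 chain and syn-diaxial to the C6 methyl, so C10 is the less stable epimer. In the eastern half, ring C is a cross-conjugated 2-hydroxycyclohexa-2,5-dienone (C6', C7'=C8'(OH), C9'=O, C10'(CH3)=C11') fused along C6'–C7' to cyclohexanone ring D (C2' with two methyl groups, C3'=O, C4', C5'), and quaternary C6' (R) is its only stereocentre. C6' lies four bonds from C11, so neither half can control the other and each needs its own source of absolute configuration. The sensitive groups are the diosphenol of ring C (base, air, oxidants), the vinylogously acidic C12' methylene group, the α-alkoxy ketone of ring A, and three ketones whose α-methylene groups a base cannot tell apart, which argues for unveiling all carbonyl groups at the very end. The hard points are the C6–C11 bond between a quaternary and a tertiary carbon, the seven-membered ether that ends on fully substituted C2, the contra-thermodynamic C10 methyl, and the high oxidation level of ring C. The plan exploits two features: the oxygenated pairs C2/C3 and C6/C7 stand in the 1,5-relationship of a geranyl bis-epoxide and C11 is α to C10, so once C10 is read as a ketone, rings A and B are the folded form of an acyclic diepoxy enol ether whose carbons C1 to C11 are those of 1, while C1' to C12' plus C12 are, carbon for carbon and with the correct C6' configuration, the skeleton of 3.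

## Retrosynthetic reasoning

**22 to 20.** No skeletal bond is cut first. The oxygen functions at C3, C3' and C8' are taken back to the secondary alcohols of triol 20. Three ketones with free α-methylene groups and a diosphenol would not survive any base, ylide or oxidant needed earlier. The gain is that every earlier step meets at most one carbonyl group. The forward reaction is one global oxidation to tetraketone 21, whose C7'–H, now α to the C8' carbonyl group, tautomerises to the diosphenol of 22.

**20 to 16.** The C8'–O and C9'=O bonds are cut, through acyloin 19 and enone 17, back to 16, which carries only the tetrasubstituted C10'=C11' alkene in ring C. They are cut here because an enone in ring C makes C12'–H2 acidic and would spoil the union of the halves, and because it would compete in the methylenation and hydrogenation of ring B. The forward reactions must oxidise the endocyclic allylic CH2 (C9') and then the kinetic α'-enolate 18 at C8'.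

**16 to 14.** The C10–CH3 bond is cut through the exocyclic alkene 15, which turns C10 into the ketone of 14. This carbon is the only one that neither 1 nor 3 supplies. The ketone is what makes C11 nucleophilic in the key step. The forward sequence must deliver hydrogen to C10 from the face opposite the axial C6 methyl, which gives the required axial methyl group.

**14 to 12, the key disconnection.** Two bonds are cut in one stroke, O–C2 of ring A and C6–C11 of ring B. The C3 oxygen and the ring oxygen are returned to the C2–C3 and C6–C7 epoxides of the acyclic silyl enol ether 12.

- Why here: C6–C11 is the most hindered bond of the molecule. On a preformed ring B, C11 is neopentyl and the C10 ketone enolises towards C9, so the bridge cannot be attached afterwards. An intramolecular closure with the bridge and the whole eastern half already in place reduces the problem to a six-membered chair transition state.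
- What is gained: the precursor has no ring in its western half and no stereocentre there beyond the three epoxide carbons. The step returns both rings, the quaternary centre C6, C7 and C11.
- What the forward reaction must do: relay a positive charge from C2 through the second epoxide oxygen (epoxonium ion 13) to C6 and end it by C–C bond formation at C11.
- Why it is not the obvious plan: most plans would join two finished bicycles, whereas here the western bicycle does not exist until the C29 chain is complete.

**12 to 2 and 7.** The C11–C12 bond is cut. A ketone flanked by CH2 groups at C9 and C11 cannot be enolised regioselectively. The enol ether is therefore derived from enone 11 by 1,4-addition of a hydrosilane, which fixes the double bond at C10=C11 and, through the s-cis enone, its Z geometry. Enone 11 is opened by a retro-aldol condensation (through 10 and 9) into methyl ketone 2, which reacts through its kinetic enolate 8 at the C11 methyl group, and aldehyde 7. The union thus falls on an unhindered position and divides the carbons 13 + 16.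

**2 to 1.** The four C–O bonds of the two epoxides are cut. Both trisubstituted alkenes of 1 belong to the substrate class for which the chiral dioxirane epoxidation is most reliable, and one catalyst sets C3, C6 and C7 in one operation. C6 and C7 then carry all the stereochemical information of the western half.

**7 to 3.** The eastern aldehyde is traced through 6, 5 and 4 to the chiral pool lactone 3. Its lactone carbonyl carbon becomes C12, its CH2 becomes C12', and its angular methyl-bearing carbon is C6' in the correct configuration. The stereocentres of 3 at C10', C11' and later C7' are erased on purpose. The forward steps must add the C3' oxygen by enzymatic C–H hydroxylation, open the lactone to the tetrasubstituted alkene, and adjust C12 to the aldehyde.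

## Alternatives that were turned down

Alternative 1: The textbook cut is the sp3–sp2 bond C12'–C11' between two finished bicycles, the C11-vinyl oxepane A1 and the ring C enol triflate A2. The forward key step is hydroboration of the vinyl group of A1 followed by B-alkyl Suzuki coupling with A2. The coupling itself is safe, but it closes no ring and sets no stereocentre, so every hard feature is pushed into the fragments. In A1 the two-carbon branch must be placed on C11 of a preformed ring B next to quaternary C6. A ring B ketone at C10 enolises away from C6, so the branch needs a detour, and the C6–C11 bond, the oxepane and four stereocentres still have to be made one after the other. A2 needs a carbonyl group at C11' flanked by quaternary C6', and ring C must still be oxidised three times after the coupling. Two separate stereocontrolled bicycle syntheses plus that endgame cost clearly more steps than the chosen route.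

Alternative 2: Ring C is read as a dearomatised catechol and the C5'–C6' bond of ring D is cut, which leads to the hexasubstituted catechol iodide A3. The forward key step is a base-induced para-alkylative dearomatisation in which the C9' phenoxide attacks C5' through C6' and creates ring D, the quaternary centre and the dienone at once. It was turned down for four reasons.
- The two faces of the flat ring differ only through the C3' substituent, which is 1,4 to C6', and the western stereocentres are too remote, so no element controls C6'.
- O-alkylation competes with attack at a methyl-bearing ring carbon, and the product can return to an arene by dienone–phenol rearrangement.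
- The C3' ketone must be masked, since a leaving group β to it would eliminate.
- An arene with six different substituents, one of them a tert-alkyl group between OH and CH3, costs more steps than ring D is worth.

Alternative 3: All four ring-forming bonds (O–C2, C6–C11, C2'–C7', C6'–C11') are cut at once, back to the acyclic all-(S) triepoxide A4. The forward key step is a two-directional Lewis acid polycyclisation from both chain ends. It was turned down for four reasons.
- Three of six nearly identical trisubstituted alkenes of a C30 chain cannot be epoxidised selectively, so A4 must be assembled from pre-epoxidised halves anyway.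
- Both cascades end in tertiary cations at C10 and C10' that can each lose a proton in three directions.
- The two resulting alkenes sit in almost identical surroundings, although one must be reduced and the other turned into an enone.
- Ring C still lacks all its oxygen, and the eastern decalin, which 3 offers for free with C6' secured, would be bought with the riskiest part of the step.

Key step: step 9

Assumption: the configuration written in the SMILES string is taken as the absolute configuration of 22 (6S,7S,10R,11R,6'R in the numbering used here); 1 is used as the pure E isomer; the L-fructose-derived Shi ketone and the P450 variant are catalysts and their preparation is not counted.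

## Steps

Step 1
Reactants: 1 (E)-geranylacetone [(5E)-6,10-dimethylundeca-5,9-dien-2-one]
Product: 2 (3S,6S,7S)-diepoxy ketone, 4-[(2S,3S)-3-{2-[(2S)-3,3-dimethyloxiran-2-yl]ethyl}-3-methyloxiran-2-yl]butan-2-one
Conditions: L-fructose-derived Shi ketone (cat.), KHSO5 (as 2KHSO5·KHSO4·K2SO4), K2CO3, Bu4NHSO4, Na2B4O7 buffer pH 10.5, MeCN/CH2(OMe)2/H2O, 0 °C
Reagents that add atoms: potassium peroxymonosulfate, [K+].[O-]S(=O)(=O)OO
Why: Shi asymmetric epoxidation; the chiral dioxirane attacks both trisubstituted alkenes through the spiro transition state, and the L-fructose-derived catalyst should give the S configuration at C3, C6 and C7 with retention of the E geometry (C5 and C8 trans on the oxirane). The saturated ketone is inert, and two independent enantioselective events raise the enantiomeric purity of the major diastereomer.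

Step 2
Reactants: 3 (+)-sclareolide
Product: 4 (3'S)-3'-hydroxysclareolide (3β-hydroxysclareolide, equatorial OH on ring D)
Conditions: C3'-selective cytochrome P450-BM3 variant (E. coli lysate), NADP+ (cat.), glucose dehydrogenase, D-glucose, air, phosphate buffer pH 8, rt
Reagents that add atoms: dioxygen, O=O
Why: Enzymatic C–H hydroxylation by a P450 monooxygenase; this very lactone is a known substrate that engineered BM3 variants and fungal whole cells hydroxylate at the equatorial C3'–H, whereas chemical oxidants prefer the neighbouring C4' methylene group. The enzyme pocket sets C3', which is erased again in step 15.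

Step 3
Reactants: 4 (3'S)-3'-hydroxysclareolide
Product: 5 methyl 2-[(4aR,6S,8aS)-6-hydroxy-2,5,5,8a-tetramethyl-3,4,4a,5,6,7,8,8a-octahydronaphthalen-1-yl]acetate (C10'=C11' alkene, C12 methyl ester)
Conditions: H2SO4, MeOH, reflux
Reagents that add atoms: methanol, CO
Why: Acid ionises the tertiary C10'–O bond of the lactone, Fischer esterification traps the acid, and reversible protonation (E1, thermodynamic control) should funnel the alkene isomers to the tetrasubstituted C10'=C11' alkene, as known for the parent lactone. C6' and C7' are untouched and the hindered secondary C3' alcohol should survive.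

Step 4
Reactants: 5 hydroxy ester
Product: 6 tert-butyldimethylsilyl ether of 5
Conditions: t-BuMe2SiCl, imidazole, DMF, 50 °C
Reagents that add atoms: tert-butyldimethylsilyl chloride, CC(C)(C)[Si](C)(C)Cl
Why: Standard silylation of a secondary alcohol; the ether withstands hydride, amide base, silyl triflate, ylide and chromium reagents and falls in step 14 together with the western silyl ether.

Step 5
Reactants: 6 silyl ether ester
Product: 7 2-[(4aR,6S,8aS)-6-(tert-butyldimethylsilyloxy)-2,5,5,8a-tetramethyl-3,4,4a,5,6,7,8,8a-octahydronaphthalen-1-yl]acetaldehyde (C12 aldehyde)
Conditions: i-Bu2AlH (1.1 equiv), CH2Cl2, −78 °C; aq. potassium sodium tartrate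
Reagents that add atoms: none
Why: Partial reduction of an ester; at −78 °C the tetrahedral aluminium hemiacetal persists until work-up, so the reduction stops at the aldehyde. The tetrasubstituted alkene has no drive to move into conjugation under these neutral conditions.

Step 6
Reactants: 2 diepoxy ketone; 7 aldehyde
Product: 9 β-hydroxy ketone (aldol adduct; C12 carbinol as a mixture of epimers; other centres as in 2 and 7), via lithium enolate 8 (not isolated)
Conditions: LiN(i-Pr)2, THF, −78 °C, 2; then 7, −78 °C; aq. NH4Cl
Reagents that add atoms: lithium diisopropylamide, [Li+].CC(C)[N-]C(C)C (lithium of 8 only)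
Why: Directed aldol addition; kinetic deprotonation takes the C11 methyl group of the methyl ketone, and addition to the aldehyde at −78 °C is faster than proton transfer or attack on the trisubstituted epoxides. The new C12 carbinol centre is removed in step 7, so its configuration does not matter.

Step 7
Reactants: 9 β-hydroxy ketone
Product: 11 (E)-enone C10(=O)–C11H=C12H–C12'H2, via mesylate 10 (not isolated)
Conditions: MeSO2Cl, Et3N, CH2Cl2, 0 °C to rt
Reagents that add atoms: methanesulfonyl chloride, CS(=O)(=O)Cl (its atoms stay in 10 only and leave again)
Why: Mesylation and E1cB elimination of a β-sulfonyloxy ketone, which gives the E enone for steric reasons. The weak amine base keeps the doubly allylic C12' methylene group and the epoxides intact.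

Step 8
Reactants: 11 (E)-enone
Product: 12 (Z)-triethylsilyl enol ether C10(OSiEt3)=C11H–C12H2 (OSi and C12 cis, C9 and C12 trans)
Conditions: RhCl(PPh3)3 (cat.), Et3SiH, THF, 50 °C
Reagents that add atoms: triethylsilane, CC[SiH](CC)CC
Why: Rhodium-catalysed 1,4-hydrosilylation of an enone with a monohydrosilane; it places the enol double bond regiospecifically at C10=C11, which enolisation of the saturated ketone could not do. Delivery through the s-cis enone should give the Z isomer; the epoxides, the silyl ether and the tetrasubstituted alkene are not substrates.

Step 9
Reactants: 12 (Z)-triethylsilyl enol ether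
Product: 14 bicyclic keto silyl ether (rings A and B closed; C10 ketone; C3–OSiEt3; 3S,6S,7S,11S with C11–H anti to the C6 methyl), via epoxonium triflate 13 (not isolated)
Conditions: Et3SiOTf, 2,6-di-tert-butyl-4-methylpyridine, CH2Cl2, −78 °C; aq. NaHCO3
Reagents that add atoms: triethylsilyl trifluoromethanesulfonate, CC[Si](CC)(CC)OS(=O)(=O)C(F)(F)F
Why: The silyl triflate silylates the terminal C2–C3 epoxide, and as the bond from tertiary C2 to oxygen stretches, the oxygen of the C6–C7 epoxide attacks C2 to give the bicyclic epoxonium ion 13; the enol ether opens 13 at tertiary C6 through C11, and loss of the enol silyl group to triflate gives the C10 ketone and returns the promoter, so the step is in sum an isomerisation (the same silyl group is used in 12 and in the promoter so that only one silyl ether can form). The closest known reaction type is the silyl-triflate-promoted tandem oxa- and carbacyclisation of 1,5-diepoxides terminated by silyl enol ethers or allylsilanes, which gives this same trans-fused oxepane–cyclohexane motif. Ring A closes in the endo mode (7-endo with respect to the C2–C3 epoxide, C–O bond made at the more substituted carbon), and ring B closes by 6-endo opening of the epoxonium ion at C6 with the enol ether reacting enol-endo. C7 keeps its epoxide configuration and C6 is inverted by backside attack of C11, so both are fixed by step 1, and the trans arrangement of C5 and C8 on the oxirane makes the ring fusion trans with the C6 methyl axial. C11 is set by the chair-like folding, in which C12, trans to C9 on the Z enol ether, becomes equatorial and C11–H anti to the C6 methyl; this is also the more stable α-epimer of the ketone, so any leakage can be corrected by mild base. The step needs endo over exo opening at both oxiranes, which the tertiary carbons C2 and C6 secure by carrying the positive charge. It also needs C- over O-attack and survival of the enol ether, which the low temperature and the hindered, non-nucleophilic base secure. Finally, the C10'=C11' alkene must stay silent, which it should because it could only close a nine-membered ring.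

Step 10
Reactants: 14 bicyclic keto silyl ether
Product: 15 exocyclic alkene (C10=CH2)
Conditions: Ph3PCH3Br, KOt-Bu, THF, 0 °C to reflux
Reagents that add atoms: methyltriphenylphosphonium bromide, C[P+](c1ccccc1)(c1ccccc1)c1ccccc1.[Br-]
Why: Wittig methylenation of the only carbonyl group in the molecule, well known for cyclohexanones of this substitution pattern. Reversible enolisation under the basic conditions can only confirm the equatorial, more stable C11 epimer.

Step 11
Reactants: 15 exocyclic alkene
Product: 16 (10R)-methyl compound (axial C10 methyl, cis to the C11 chain)
Conditions: H2 (1 atm), PtO2, EtOAc, rt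
Reagents that add atoms: none
Why: Heterogeneous syn-hydrogenation; the axial C6 methyl, 1,3 to C10, blocks the upper face of the methylenecyclohexane, so hydrogen should reach C10 from the opposite face and push the new methyl group into the axial position, as is usual for methylenecyclohexanes with a syn-axial methyl group. The tetrasubstituted C10'=C11' alkene is inert under these conditions.

Step 12
Reactants: 16 (10R)-methyl compound
Product: 17 C9' enone (C9'=O conjugated with C10'=C11')
Conditions: CrO3, 3,5-dimethylpyrazole, CH2Cl2, −20 °C
Reagents that add atoms: chromium trioxide, O=[Cr](=O)=O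
Why: Allylic oxidation with a hexavalent chromium–pyrazole complex; of the three allylic sites, the endocyclic C9' methylene group has an axial C–H bond aligned with the π system and gives the planar ring enone. C12' is shielded by the C6' methyl group and its ketone could not become coplanar, and the methyl group reacts more slowly; the same site selectivity is known for the parent homodrimenyl series.

Step 13
Reactants: 17 C9' enone
Product: 19 α'-hydroxy enone (acyloin; C8'–OH on the face opposite the C6' methyl), via lithium dienolate 18 (not isolated)
Conditions: LiN(i-Pr)2, THF, −78 °C; 2-(phenylsulfonyl)-3-phenyloxaziridine, −78 °C; aq. NH4Cl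
Reagents that add atoms: 2-(phenylsulfonyl)-3-phenyloxaziridine, O=S(=O)(N1OC1c1ccccc1)c1ccccc1; lithium diisopropylamide, [Li+].CC(C)[N-]C(C)C (lithium of 18 only)
Why: Davis enolate hydroxylation; kinetic deprotonation of an enone takes the α' position C8' rather than the γ position C12', and the enone is the only carbonyl group present. The oxaziridine should approach anti to the axial C6' and C2' methyl groups; the new centre is erased in step 15.

Step 14
Reactants: 19 α'-hydroxy enone
Product: 20 triol (C3–OH, C3'–OH, C8'–OH)
Conditions: HF·pyridine, THF, 0 °C to rt
Reagents that add atoms: none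
Why: Fluoride-driven cleavage of both silyl ethers in one operation; the buffered acidic medium avoids base-induced ketol shifts and air oxidation of the acyloin.

Step 15
Reactants: 20 triol
Product: 22 sodwanone B, via tetraketone 21 (not isolated)
Conditions: Dess–Martin periodinane (excess), CH2Cl2, rt; then Et3N (cat.)
Reagents that add atoms: none
Why: Dess–Martin oxidation of all three secondary alcohols under nearly neutral conditions gives 21, whose C7'–H is α to the new C8' carbonyl group. Enolisation towards C7' gives the fully substituted, hydrogen-bonded, cross-conjugated diosphenol, which is the stable tautomer found in the target; C6, C7, C10, C11 and C6' have no pathway for epimerisation.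

## Compound list

1 | (E)-geranylacetone | CC(=O)CC/C=C(\C)CCC=C(C)C | starting material
2 | (3S,6S,7S)-diepoxy ketone | CC(=O)CC[C@@H]1O[C@@]1(C)CC[C@@H]1OC1(C)C | intermediate
3 | (+)-sclareolide | C[C@]12CCCC(C)(C)[C@@H]1CC[C@@]3(C)OC(=O)C[C@H]23 | starting material
4 | (3'S)-3'-hydroxysclareolide | C[C@]12CC[C@H](O)C(C)(C)[C@@H]1CC[C@@]3(C)OC(=O)C[C@H]23 | intermediate
5 | hydroxy ester with C10'=C11' alkene | CC1=C(CC(=O)OC)[C@@]2(C)CC[C@H](O)C(C)(C)[C@@H]2CC1 | intermediate
6 | tert-butyldimethylsilyl ether of 5 | CC1=C(CC(=O)OC)[C@@]2(C)CC[C@H](O[Si](C)(C)C(C)(C)C)C(C)(C)[C@@H]2CC1 | intermediate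
7 | eastern C12 aldehyde | CC1=C(CC=O)[C@@]2(C)CC[C@H](O[Si](C)(C)C(C)(C)C)C(C)(C)[C@@H]2CC1 | intermediate
8 | lithium enolate of 2 (C10=C11) | [Li+].C=C([O-])CC[C@@H]1O[C@@]1(C)CC[C@@H]1OC1(C)C | intermediate
9 | β-hydroxy ketone (aldol adduct, C12 epimers) | CC1=C(CC(O)CC(=O)CC[C@@H]2O[C@@]2(C)CC[C@@H]2OC2(C)C)[C@@]2(C)CC[C@H](O[Si](C)(C)C(C)(C)C)C(C)(C)[C@@H]2CC1 | intermediate
10 | C12 mesylate of 9 | CC1=C(CC(CC(=O)CC[C@@H]2O[C@@]2(C)CC[C@@H]2OC2(C)C)OS(C)(=O)=O)[C@@]2(C)CC[C@H](O[Si](C)(C)C(C)(C)C)C(C)(C)[C@@H]2CC1 | intermediate
11 | (E)-enone | CC1=C(C/C=C/C(=O)CC[C@@H]2O[C@@]2(C)CC[C@@H]2OC2(C)C)[C@@]2(C)CC[C@H](O[Si](C)(C)C(C)(C)C)C(C)(C)[C@@H]2CC1 | intermediate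
12 | (Z)-triethylsilyl enol ether | CC1=C(CC/C=C(\O[Si](CC)(CC)CC)CC[C@@H]2O[C@@]2(C)CC[C@@H]2OC2(C)C)[C@@]2(C)CC[C@H](O[Si](C)(C)C(C)(C)C)C(C)(C)[C@@H]2CC1 | intermediate
13 | bicyclic epoxonium triflate | CC1=C(CC/C=C(\O[Si](CC)(CC)CC)CC[C@@H]2[O+]3[C@@]2(C)CC[C@H](O[Si](CC)(CC)CC)C3(C)C)[C@@]2(C)CC[C@H](O[Si](C)(C)C(C)(C)C)C(C)(C)[C@@H]2CC1.[O-]S(=O)(=O)C(F)(F)F | intermediate
14 | bicyclic keto silyl ether (rings A and B closed) | CC1=C(CC[C@@H]2C(=O)CC[C@@H]3OC(C)(C)[C@@H](O[Si](CC)(CC)CC)CC[C@]32C)[C@@]2(C)CC[C@H](O[Si](C)(C)C(C)(C)C)C(C)(C)[C@@H]2CC1 | intermediate
15 | exocyclic alkene (C10=CH2) | CC1=C(CC[C@@H]2C(=C)CC[C@@H]3OC(C)(C)[C@@H](O[Si](CC)(CC)CC)CC[C@]32C)[C@@]2(C)CC[C@H](O[Si](C)(C)C(C)(C)C)C(C)(C)[C@@H]2CC1 | intermediate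
16 | (10R)-methyl compound | CC1=C(CC[C@@H]2[C@H](C)CC[C@@H]3OC(C)(C)[C@@H](O[Si](CC)(CC)CC)CC[C@]32C)[C@@]2(C)CC[C@H](O[Si](C)(C)C(C)(C)C)C(C)(C)[C@@H]2CC1 | intermediate
17 | C9' enone | CC1=C(CC[C@@H]2[C@H](C)CC[C@@H]3OC(C)(C)[C@@H](O[Si](CC)(CC)CC)CC[C@]32C)[C@@]2(C)CC[C@H](O[Si](C)(C)C(C)(C)C)C(C)(C)[C@@H]2CC1=O | intermediate
18 | lithium dienolate of 17 (C8'=C9') | [Li+].CC1=C(CC[C@@H]2[C@H](C)CC[C@@H]3OC(C)(C)[C@@H](O[Si](CC)(CC)CC)CC[C@]32C)[C@@]2(C)CC[C@H](O[Si](C)(C)C(C)(C)C)C(C)(C)[C@@H]2C=C1[O-] | intermediate
19 | α'-hydroxy enone (C8'–OH) | CC1=C(CC[C@@H]2[C@H](C)CC[C@@H]3OC(C)(C)[C@@H](O[Si](CC)(CC)CC)CC[C@]32C)[C@@]2(C)CC[C@H](O[Si](C)(C)C(C)(C)C)C(C)(C)[C@@H]2[C@@H](O)C1=O | intermediate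
20 | triol | CC1=C(CC[C@@H]2[C@H](C)CC[C@@H]3OC(C)(C)[C@@H](O)CC[C@]32C)[C@@]2(C)CC[C@H](O)C(C)(C)[C@@H]2[C@@H](O)C1=O | intermediate
21 | tetraketone | CC1=C(CC[C@@H]2[C@H](C)CC[C@@H]3OC(C)(C)C(=O)CC[C@]32C)[C@@]2(C)CCC(=O)C(C)(C)[C@@H]2C(=O)C1=O | intermediate
22 | sodwanone B | CC1=C(CC[C@@H]2[C@H](C)CC[C@@H]3OC(C)(C)C(=O)CC[C@]32C)[C@@]2(C)CCC(=O)C(C)(C)C2=C(O)C1=O | target

## Step count and least certain steps

Total step count: 15. Longest linear sequence: 14 steps (3 to 22, steps 2 to 15); the western branch adds step 1.

**Step 9 (key step).** The most likely failure is interruption of the charge relay. This could happen by silylation of the inner epoxide first, exo opening to a smaller ether ring, a 1,2-hydride shift of an activated epoxide, or protodesilylation of the enol ether by adventitious acid before the C–C bond forms.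

Fallback, from 12 back to the route at 15: the terminating nucleophile is changed to an acid-stable allylsilane, which also makes the Wittig step unnecessary. CsF and PhNTf2 convert 12 with retention of geometry into the (Z)-enol triflate F1. Kumada coupling with Me3SiCH2MgCl and Pd(PPh3)4 (zerovalent palladium), known to spare trisubstituted epoxides, gives the allylsilane F2. MeAlCl2 in CH2Cl2 at −78 °C should then trigger the same oxa- and carbacyclisation, ended by loss of the silyl group, to give the methylene alcohol F3. Silylation of F3 with Et3SiCl and imidazole gives 15.

**Step 11.** What may go wrong is poor facial selectivity on the catalyst surface, or migration of the exocyclic double bond into ring B before reduction, which would endanger C11.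

Fallback, from 15 back at 16: the hydrogen atom is delivered by a sterically far more demanding reagent, and the carbon is deoxygenated afterwards. Hydroboration with 9-BBN from the face opposite the C6 methyl and oxidation with NaOH/H2O2 gives the axial hydroxymethyl compound F4. Treatment with I2, PPh3 and imidazole gives the primary iodide F5, and radical reduction with Bu3SnH/AIBN gives 16.

**Step 12.** What may go wrong is poor site selectivity among C9', C12' and the C10' methyl group, over-oxidation to an ene-dione, or loss of the triethylsilyl group.

Fallback, from 16 back at 17: the radical-type oxidation is replaced by a pericyclic one. SeO2 (cat.) with t-BuOOH reacts by an ene reaction and [2,3]-sigmatropic shift, a sequence that prefers the endocyclic methylene group of a ring alkene, and gives the C9' allylic alcohol F6. MnO2, which oxidises only allylic alcohols, then gives 17.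

**Step 3.** What may go wrong is incomplete convergence of the alkene isomers on the tetrasubstituted position, and relactonisation with epimerisation at C10'.

Fallback, from 4 back at 7, which separates ring opening, elimination and isomerisation:
- Silylation gives the lactone silyl ether F7.
- MeNH(OMe)·HCl with i-PrMgCl gives the hydroxy Weinreb amide F8.
- SOCl2/pyridine at low temperature gives the exocyclic alkene F9.
- Catalytic I2 in warm benzene moves the double bond to give the tetrasubstituted alkene amide F10.
- i-Bu2AlH gives 7.

**Step 7 (with step 6).** What may go wrong is proton transfer from the enolisable aldehyde during the aldol addition, retro-aldol cleavage, and base-induced migration of the new double bond through the doubly allylic C12' methylene group.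

Fallback, from 7 back at 11: the enone is made by olefination under very mild base. The dianion of dimethyl (2-oxopropyl)phosphonate (NaH, then n-BuLi) is alkylated with geranyl bromide at its terminal carbon to give the dienyl ketophosphonate F11. Shi epoxidation as in step 1 gives the diepoxy ketophosphonate F12. Horner–Wadsworth–Emmons reaction of F12 with 7 (LiCl, i-Pr2NEt, MeCN) gives 11.

## Further compounds

F1 | step 9 | (Z)-enol triflate | CC1=C(CC/C=C(\OS(=O)(=O)C(F)(F)F)CC[C@@H]2O[C@@]2(C)CC[C@@H]2OC2(C)C)[C@@]2(C)CC[C@H](O[Si](C)(C)C(C)(C)C)C(C)(C)[C@@H]2CC1
F2 | step 9 | allylsilane | CC1=C(CC/C=C(\C[Si](C)(C)C)CC[C@@H]2O[C@@]2(C)CC[C@@H]2OC2(C)C)[C@@]2(C)CC[C@H](O[Si](C)(C)C(C)(C)C)C(C)(C)[C@@H]2CC1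
F3 | step 9 | methylene alcohol (C3–OH, C10=CH2) | CC1=C(CC[C@@H]2C(=C)CC[C@@H]3OC(C)(C)[C@@H](O)CC[C@]32C)[C@@]2(C)CC[C@H](O[Si](C)(C)C(C)(C)C)C(C)(C)[C@@H]2CC1
F4 | step 11 | axial hydroxymethyl compound | CC1=C(CC[C@@H]2[C@H](CO)CC[C@@H]3OC(C)(C)[C@@H](O[Si](CC)(CC)CC)CC[C@]32C)[C@@]2(C)CC[C@H](O[Si](C)(C)C(C)(C)C)C(C)(C)[C@@H]2CC1
F5 | step 11 | primary iodide | CC1=C(CC[C@@H]2[C@H](CI)CC[C@@H]3OC(C)(C)[C@@H](O[Si](CC)(CC)CC)CC[C@]32C)[C@@]2(C)CC[C@H](O[Si](C)(C)C(C)(C)C)C(C)(C)[C@@H]2CC1
F6 | step 12 | C9' allylic alcohol | CC1=C(CC[C@@H]2[C@H](C)CC[C@@H]3OC(C)(C)[C@@H](O[Si](CC)(CC)CC)CC[C@]32C)[C@@]2(C)CC[C@H](O[Si](C)(C)C(C)(C)C)C(C)(C)[C@@H]2C[C@H]1O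
F7 | step 3 | lactone silyl ether | C[C@]12CC[C@H](O[Si](C)(C)C(C)(C)C)C(C)(C)[C@@H]1CC[C@@]3(C)OC(=O)C[C@H]23
F8 | step 3 | hydroxy Weinreb amide | C[C@]12CC[C@H](O[Si](C)(C)C(C)(C)C)C(C)(C)[C@@H]1CC[C@@](C)(O)[C@@H]2CC(=O)N(C)OC
F9 | step 3 | exocyclic alkene amide | C[C@]12CC[C@H](O[Si](C)(C)C(C)(C)C)C(C)(C)[C@@H]1CCC(=C)[C@@H]2CC(=O)N(C)OC
F10 | step 3 | tetrasubstituted alkene amide | CC1=C(CC(=O)N(C)OC)[C@@]2(C)CC[C@H](O[Si](C)(C)C(C)(C)C)C(C)(C)[C@@H]2CC1
F11 | step 7 | dienyl ketophosphonate | COP(=O)(CC(=O)CC/C=C(\C)CCC=C(C)C)OC
F12 | step 7 | diepoxy ketophosphonate | COP(=O)(CC(=O)CC[C@@H]1O[C@@]1(C)CC[C@@H]1OC1(C)C)OC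
A1 | alternative 1 | C11-vinyl oxepane bicycle | C=C[C@@H]1[C@H](C)CC[C@@H]2OC(C)(C)[C@@H](O[Si](C)(C)C(C)(C)C)CC[C@]21C
A2 | alternative 1 | ring C enol triflate | CC1=C(OS(=O)(=O)C(F)(F)F)[C@@]2(C)CC[C@H](O[Si](C)(C)C(C)(C)C)C(C)(C)[C@@H]2CC1
A3 | alternative 2 | hexasubstituted catechol iodide | Cc1c(CC[C@@H]2[C@H](C)CC[C@@H]3OC(C)(C)C(=O)CC[C@]32C)c(C)c(C(C)(C)C(CCI)O[Si](C)(C)C(C)(C)C)c(O)c1O
A4 | alternative 3 | all-(S) acyclic triepoxide | CC1(C)O[C@H]1CC[C@]1(C)O[C@H]1CC/C(C)=C/CC/C=C(\C)CC/C=C(\C)CC[C@@H]1OC1(C)C
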